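Ring A would be closed at C-1–C-2 by a Prins cyclization–pinacol rearrangement that at the same time enlarges a cyclopentane into ring B.

**Retrosynthetic overview**

- The target is the cis-fused 2α-angeloyloxy-labd-7-en-15-oic acid (labdane numbering C-1 to C-20 throughout). Ester hydrolysis and O-2 angeloylation come last; the side chain is cut at C-11–C-12 (hydroboration of a 9(11)-methylene diene, then alkyl–alkyl Suzuki–Miyaura coupling with a bromo ester that carries C-13).
- The diene comes from a cis-fused decalone with a C-9 ketone and a 2α-hydroxyl by α-methylation, Saegusa–Ito oxidation and Wittig methylenation; that decalone comes from its C-2 epimer by inversion with participation of the C-9 carbonyl oxygen.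
- Key disconnection: C-1–C-2 (closure of ring A) together with C-5–C-10. The decalone ⇐ a monocyclic 1-isopropenylcyclopentanol silyl ether carrying a CMe2CH2CHO chain, by Prins cyclization–pinacol rearrangement; C-1 is the CH2 terminus of the isopropenyl group and C-2 the aldehyde carbon.
- Enabling feature: in ring A the oxygen-bearing C-2 is joined through the C-1 methylene to the methyl-bearing quaternary C-10, which is vicinal to C-9 of ring B. With a carbonyl at C-9, O–C-2–C-1–C-10(CH3)–C-9=O is a γ-oxygenated ketone with a quaternary α-carbon, the retron of a Prins–pinacol event, and C-5–C-10 is the bond made by the 1,2-shift.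
- Ring order: the cyclopentane (C-5 to C-9) is bought. In the key step ring A closes at C-1–C-2, first as a seven-membered ring, and the 1,2-shift of C-5 contracts it to six while enlarging the cyclopentane to ring B. The aldehyde precursor comes from a Claisen rearrangement with prenol, asymmetric hydrogenation under dynamic kinetic resolution (C-5), isopropenylcerium addition and aldehyde-selective Wacker oxidation.

Key step: step 7

Remark: the stereodescriptors of the given structure define a cis-fused decalin with H-5, CH3-10 and H-9 on one face (β) and the C-2 oxygen and the C-9 side chain on the other (α); the route is planned for exactly this isomer.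

**Route**

Step 1
Reactants: 1 1,1-dimethoxycyclopentane; 2 3-methylbut-2-en-1-ol (prenol)
Product: 5 rac-2-(2-methylbut-3-en-2-yl)cyclopentan-1-one, via mixed ketal 3 (not isolated), via allyl vinyl ether 4 (not isolated)
Conditions: propionic acid (cat.), xylene, 140 °C, MeOH distilled off
Reagents that add atoms: none
Why: Acid-catalysed ketal exchange and loss of methanol give allyl vinyl ether 4, whose thermal [3,3] Claisen rearrangement joins the tertiary carbon of the prenyl unit (C-4) to the ring α-carbon (C-5) and leaves the vinyl group that becomes C-3/C-2; the product is racemic at this stage.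

Step 2
Reactants: 5 rac-2-(2-methylbut-3-en-2-yl)cyclopentan-1-one
Product: 6 (1R,2R)-2-(2-methylbut-3-en-2-yl)cyclopentan-1-ol (cis)
Conditions: H2 (8 atm), RuCl2[(S)-binap][(R,R)-dpen] (0.5 mol %), t-BuOK (5 mol %), 2-propanol, 25 °C
Reagents that add atoms: none
Why: Noyori asymmetric hydrogenation with dynamic kinetic resolution: the base racemises the α-centre through the enolate while the catalyst reduces one enantiomer faster and from the face anti to the tert-alkyl group, so the cis alcohol of the 2R (C-5) series should result with the terminal alkene untouched (the antipodal complex would be taken if the sense proved opposite).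

Step 3
Reactants: 6 (1R,2R)-2-(2-methylbut-3-en-2-yl)cyclopentan-1-ol
Product: 7 (2R)-2-(2-methylbut-3-en-2-yl)cyclopentan-1-one
Conditions: Dess–Martin periodinane, NaHCO3, CH2Cl2, 0 °C → rt
Reagents that add atoms: none
Why: Dess–Martin oxidation under buffered, non-basic conditions returns the ketone without enolisation, so the C-5 centre set in step 2 should be kept.

Step 4
Reactants: 7 (2R)-2-(2-methylbut-3-en-2-yl)cyclopentan-1-one; 8 isopropenylmagnesium bromide
Product: 9 (1R,2R)-2-(2-methylbut-3-en-2-yl)-1-(prop-1-en-2-yl)cyclopentan-1-ol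
Conditions: CeCl3 (anhydrous), THF, −78 → 0 °C; aq. NH4Cl
Reagents that add atoms: none
Why: Organocerium 1,2-addition to a hindered, enolisable ketone without deprotonation; the reagent attacks anti to the α-tert-alkyl group, which places the isopropenyl group trans to the side chain (hydroxyl cis) at the new centre C-9.

Step 5
Reactants: 9 (1R,2R)-2-(2-methylbut-3-en-2-yl)-1-(prop-1-en-2-yl)cyclopentan-1-ol
Product: 10 triethyl{[(1R,2R)-2-(2-methylbut-3-en-2-yl)-1-(prop-1-en-2-yl)cyclopentyl]oxy}silane
Conditions: Et3SiOTf, 2,6-lutidine, CH2Cl2, −78 → 0 °C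
Reagents that add atoms: triethylsilyl trifluoromethanesulfonate, CC[Si](CC)(CC)OS(=O)(=O)C(F)(F)F
Why: Silylation of a hindered tertiary alcohol with a silyl triflate; the silyl ether prevents lactol formation with the later aldehyde and serves as the pinacol trigger in step 7.

Step 6
Reactants: 10 triethyl{[(1R,2R)-2-(2-methylbut-3-en-2-yl)-1-(prop-1-en-2-yl)cyclopentyl]oxy}silane
Product: 11 3-methyl-3-[(1R,2R)-2-(prop-1-en-2-yl)-2-(triethylsilyloxy)cyclopentyl]butanal
Conditions: PdCl2(PhCN)2 (10 mol %), CuCl2·2H2O (10 mol %), AgNO2 (5 mol %), O2 (1 atm), t-BuOH/MeNO2 (15:1), rt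
Reagents that add atoms: dioxygen, O=O
Why: Nitrite-modified, aldehyde-selective Wacker oxidation: the quaternary allylic carbon C-4 steers oxygen to the terminal carbon C-2, and the 1,1-disubstituted isopropenyl group and the silyl ether are expected to stay intact.

Step 7
Reactants: 11 3-methyl-3-[(1R,2R)-2-(prop-1-en-2-yl)-2-(triethylsilyloxy)cyclopentyl]butanal
Product: 13 (4aR,7R,8aS)-7-hydroxy-5,5,8a-trimethyloctahydronaphthalen-1(2H)-one, via cycloheptyl cation 12 (not isolated)
Conditions: SnCl4 (1.1 equiv), CH2Cl2, −78 → −23 °C; aq. NaHCO3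
Reagents that add atoms: none
Why: SnCl4 activates the aldehyde and the isopropenyl π-bond attacks C-2 through its CH2 terminus C-1, closing a seven-membered ring (7-endo-trig on the alkene; C-9, C-10, C-1, C-2, C-3, C-4, C-5) and leaving a tertiary cation at C-10 next to the silyloxy carbon C-9; the C-5–C-9 ring bond then shifts suprafacially to C-10, which contracts the new ring to six-membered ring A and at once enlarges the cyclopentane to the cyclohexanone ring B, after which chloride takes the silyl group. The closest known reaction type is the Prins cyclization–pinacol rearrangement used for ring-enlarging cyclohexane annulation of 1-alkenylcycloalkanol silyl ethers bearing a three-atom tether to the electrophilic carbon. C-5 migrates with retention and can bond only to the face of C-10 that it already covers, so with the isopropenyl group trans to the side chain H-5 ends up anti to C-9 and gauche to the C-10 methyl group: the decalin must be cis-fused and the configuration of the new quaternary centre C-10 is dictated by C-5. C-2 is set in the Prins event: the tin-bound oxygen should take the equatorial site of the chair-like ring-A array because the axial site on that face is occupied by C-9 with its silyloxy group and flanked by the axial C-4 methyl, which gives the alcohol cis to the C-10 methyl (7R), the epimer of what the target needs and the one that step 8 is designed to invert. The step needs closure by the isopropenyl group in preference to a carbonyl-ene pathway or ionisation of the silyl ether, and migration of the ring-fusion bond in preference to the C-8–C-9 bond; the gem-dimethyl group (Thorpe–Ingold effect), the absence of any other nucleophilic alkene, the silyloxy group as electron source and the alignment of the C-5–C-9 bond with the empty orbital in the fused cation are what should secure this.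

Step 8
Reactants: 13 (4aR,7R,8aS)-7-hydroxy-5,5,8a-trimethyloctahydronaphthalen-1(2H)-one
Product: 17 (4aR,7S,8aS)-7-hydroxy-5,5,8a-trimethyloctahydronaphthalen-1(2H)-one, via triflate 14 (not isolated), via oxocarbenium ion 15 (not isolated), via hemiketal 16 (not isolated)
Conditions: Tf2O, 2,6-di-tert-butylpyridine, CH2Cl2, −78 → −20 °C; then H2O/THF, NaHCO3, 0 °C → rt
Reagents that add atoms: water, O
Why: Triflation of the equatorial alcohol is followed by ionisation with neighbouring-group participation of the C-9 ketone oxygen, which lies on the α-face 1,3-diaxial to C-2 and trans to the leaving group, so the five-membered oxocarbenium ion 15 should form with inversion at C-2; water then adds at C-9 to hemiketal 16, which opens to the ketone and the 2α (7S) alcohol, the oxygen at C-2 being the former carbonyl oxygen.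

Step 9
Reactants: 17 (4aR,7S,8aS)-7-hydroxy-5,5,8a-trimethyloctahydronaphthalen-1(2H)-one
Product: 18 (4aR,7S,8aS)-7-hydroxy-2,5,5,8a-tetramethyloctahydronaphthalen-1(2H)-one (both epimers at the new methyl-bearing carbon, labdane C-8)
Conditions: lithium diisopropylamide (2.2 equiv), THF, −78 → −30 °C; MeI, −78 → −20 °C
Reagents that add atoms: iodomethane, CI
Why: Enolate alkylation: C-8 is the only enolisable position of the C-9 ketone because C-10 is quaternary, the lithium alkoxide at C-2 is not methylated at low temperature, and the new C-8 centre is removed again in step 10.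

Step 10
Reactants: 18 (4aR,7S,8aS)-7-hydroxy-2,5,5,8a-tetramethyloctahydronaphthalen-1(2H)-one
Product: 20 (4aR,7S,8aS)-7-hydroxy-2,5,5,8a-tetramethyl-4a,5,6,7,8,8a-hexahydronaphthalen-1(4H)-one, via bis-silyl enol ether 19 (not isolated)
Conditions: lithium diisopropylamide (2.5 equiv), Me3SiCl, THF, −78 → 0 °C; then Pd(OAc)2 (1.1 equiv), MeCN, rt; then K2CO3, MeOH, 0 °C
Reagents that add atoms: none
Why: Saegusa–Ito oxidation: the tetrasubstituted silyl enol ether is palladated at C-8 and β-hydride elimination toward the ring methylene C-7 should give the conjugated endocyclic enone, the hydroxyl being masked as its trimethylsilyl ether in the same flask and released by methanolysis.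

Step 11
Reactants: 20 (4aR,7S,8aS)-7-hydroxy-2,5,5,8a-tetramethyl-4a,5,6,7,8,8a-hexahydronaphthalen-1(4H)-one
Product: 21 (2S,4aR,8aS)-4,4,7,8a-tetramethyl-8-methylidene-1,2,3,4,4a,5,8,8a-octahydronaphthalen-2-ol
Conditions: Ph3PCH3Br (4 equiv), t-BuOK (4 equiv), toluene, 90 °C
Reagents that add atoms: methyltriphenylphosphonium bromide, C[P+](c1ccccc1)(c1ccccc1)c1ccccc1.[Br-]
Why: Wittig methylenation of a hindered α-methyl enone under forcing conditions, the excess ylide compensating for the alkoxide; no stereocentre is formed.

Step 12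
Reactants: 22 (3R)-5-methoxy-3-methyl-5-oxopentanoic acid (monomethyl (R)-3-methylglutarate)
Product: 23 methyl (3S)-4-bromo-3-methylbutanoate
Conditions: HgO, Br2, CCl4, reflux, dark
Reagents that add atoms: bromine, BrBr
Why: Cristol–Firth modification of the Hunsdiecker reaction: the acyl hypobromite loses CO2 to a primary radical that takes bromine, the stereocentre is not involved (3R becomes 3S only through the change of priorities) and the methyl ester is untouched.

Step 13
Reactants: 21 (2S,4aR,8aS)-4,4,7,8a-tetramethyl-8-methylidene-1,2,3,4,4a,5,8,8a-octahydronaphthalen-2-ol; 23 methyl (3S)-4-bromo-3-methylbutanoate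
Product: 25 methyl (3R)-5-[(1R,4aR,7S,8aS)-7-hydroxy-2,5,5,8a-tetramethyl-1,4,4a,5,6,7,8,8a-octahydronaphthalen-1-yl]-3-methylpentanoate, via alkylborane 24 (not isolated)
Conditions: 9-BBN (2.2 equiv), THF, 0 °C → rt; then 23, Pd(OAc)2 (5 mol %), PCy3 (10 mol %), K3PO4·H2O, THF, rt
Reagents that add atoms: none
Why: Hydroboration followed by alkyl–alkyl Suzuki–Miyaura coupling: 9-BBN adds only to the exocyclic 1,1-disubstituted alkene, boron to C-11 and hydrogen to C-9 from the convex β-face (with the 2α-oxygen equatorial, C-1 is axial on ring B and closes the α-face), which should set 9β-H, and the primary alkylborane then couples with the primary bromide under Pd/PCy3 catalysis without touching any stereocentre.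

Step 14
Reactants: 25 methyl (3R)-5-[(1R,4aR,7S,8aS)-7-hydroxy-2,5,5,8a-tetramethyl-1,4,4a,5,6,7,8,8a-octahydronaphthalen-1-yl]-3-methylpentanoate; 26 angelic acid [(2Z)-2-methylbut-2-enoic acid]
Product: 28 methyl (3R)-3-methyl-5-[(1R,4aR,7S,8aS)-2,5,5,8a-tetramethyl-7-{[(2Z)-2-methylbut-2-enoyl]oxy}-1,4,4a,5,6,7,8,8a-octahydronaphthalen-1-yl]pentanoate, via mixed anhydride 27 (not isolated)
Conditions: 26, 2,4,6-trichlorobenzoyl chloride, Et3N, toluene, rt; then 25, toluene, 80 °C
Reagents that add atoms: none
Why: Yamaguchi-type mixed-anhydride esterification without a nucleophilic catalyst: the equatorial C-2 alcohol attacks the unhindered angeloyl carbonyl of 27, the configuration at C-2 is retained and the Z double bond should not isomerise to the tiglate under these conditions.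

Step 15
Reactants: 28 methyl (3R)-3-methyl-5-[(1R,4aR,7S,8aS)-2,5,5,8a-tetramethyl-7-{[(2Z)-2-methylbut-2-enoyl]oxy}-1,4,4a,5,6,7,8,8a-octahydronaphthalen-1-yl]pentanoate
Product: 29 (3R)-3-methyl-5-[(1R,4aR,7S,8aS)-2,5,5,8a-tetramethyl-7-{[(2Z)-2-methylbut-2-enoyl]oxy}-1,4,4a,5,6,7,8,8a-octahydronaphthalen-1-yl]pentanoic acid (CNP0248298.1)
Conditions: Me3SnOH, 1,2-dichloroethane, 70 °C; then 0.5 M aq. HCl
Reagents that add atoms: trimethyltin hydroxide, C[Sn](C)(C)O
Why: Trimethyltin hydroxide hydrolysis: the unhindered methyl ester is cleaved under near-neutral conditions while the hindered, conjugated secondary angelate and the ring alkene should stay intact, and no stereocentre is affected.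

**Compound list**

1 | 1,1-dimethoxycyclopentane | COC1(OC)CCCC1 | starting material
2 | 3-methylbut-2-en-1-ol (prenol) | CC(C)=CCO | starting material
3 | 1-methoxy-1-[(3-methylbut-2-en-1-yl)oxy]cyclopentane | COC1(OCC=C(C)C)CCCC1 | intermediate (not isolated)
4 | 1-[(3-methylbut-2-en-1-yl)oxy]cyclopent-1-ene | CC(C)=CCOC1=CCCC1 | intermediate (not isolated)
5 | rac-2-(2-methylbut-3-en-2-yl)cyclopentan-1-one | C=CC(C)(C)C1CCCC1=O | intermediate
6 | (1R,2R)-2-(2-methylbut-3-en-2-yl)cyclopentan-1-ol (cis) | O[C@@H]1CCC[C@@H]1C(C)(C)C=C | intermediate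
7 | (2R)-2-(2-methylbut-3-en-2-yl)cyclopentan-1-one | O=C1CCC[C@@H]1C(C)(C)C=C | intermediate
8 | isopropenylmagnesium bromide | C=C(C)[Mg]Br | starting material
9 | (1R,2R)-2-(2-methylbut-3-en-2-yl)-1-(prop-1-en-2-yl)cyclopentan-1-ol (isopropenyl trans to the side chain) | C=C(C)[C@@]1(O)CCC[C@@H]1C(C)(C)C=C | intermediate
10 | triethyl{[(1R,2R)-2-(2-methylbut-3-en-2-yl)-1-(prop-1-en-2-yl)cyclopentyl]oxy}silane | C=C(C)[C@@]1(O[Si](CC)(CC)CC)CCC[C@@H]1C(C)(C)C=C | intermediate
11 | 3-methyl-3-[(1R,2R)-2-(prop-1-en-2-yl)-2-(triethylsilyloxy)cyclopentyl]butanal | C=C(C)[C@@]1(O[Si](CC)(CC)CC)CCC[C@@H]1C(C)(C)CC=O | intermediate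
12 | trans-fused bicyclo[5.3.0]decyl cation (tertiary cation at C-10 beside the silyloxy carbon, C-2 oxygen bound to tin) | C[C+]1C[C@H](O[Sn-](Cl)(Cl)(Cl)Cl)CC(C)(C)[C@H]2CCC[C@]12O[Si](CC)(CC)CC | intermediate (not isolated)
13 | (4aR,7R,8aS)-7-hydroxy-5,5,8a-trimethyloctahydronaphthalen-1(2H)-one (cis-fused; hydroxyl cis to the angular methyl) | O[C@@H]1CC(C)(C)[C@H]2CCCC(=O)[C@@]2(C)C1 | intermediate
14 | trifluoromethanesulfonate of 13 | FC(F)(F)S(=O)(=O)O[C@@H]1CC(C)(C)[C@H]2CCCC(=O)[C@@]2(C)C1 | intermediate (not isolated)
15 | bridged oxocarbenium triflate (former ketone oxygen bonded to C-2 on the α-face) | C[C@]12C[C@@H]3CC(C)(C)[C@H]1CCCC2=[O+]3.[O-]S(=O)(=O)C(F)(F)F | intermediate (not isolated)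
16 | bridged hemiketal (water adduct of 15 at C-9) | C[C@]12C[C@@H]3CC(C)(C)[C@H]1CCC[C@@]2(O)O3 | intermediate (not isolated)
17 | (4aR,7S,8aS)-7-hydroxy-5,5,8a-trimethyloctahydronaphthalen-1(2H)-one (hydroxyl trans to the angular methyl) | O[C@H]1CC(C)(C)[C@H]2CCCC(=O)[C@@]2(C)C1 | intermediate
18 | (4aR,7S,8aS)-7-hydroxy-2,5,5,8a-tetramethyloctahydronaphthalen-1(2H)-one (epimers at the methyl-bearing carbon) | O[C@H]1CC(C)(C)[C@H]2CCC(C)C(=O)[C@@]2(C)C1 | intermediate
19 | bis(trimethylsilyl) derivative of 18 (silyl enol ether and silyl ether) | C[Si](C)(C)O[C@H]1CC(C)(C)[C@H]2CCC(C)=C(O[Si](C)(C)C)[C@@]2(C)C1 | intermediate (not isolated)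
20 | (4aR,7S,8aS)-7-hydroxy-2,5,5,8a-tetramethyl-4a,5,6,7,8,8a-hexahydronaphthalen-1(4H)-one | O[C@H]1CC(C)(C)[C@H]2CC=C(C)C(=O)[C@@]2(C)C1 | intermediate
21 | (2S,4aR,8aS)-4,4,7,8a-tetramethyl-8-methylidene-1,2,3,4,4a,5,8,8a-octahydronaphthalen-2-ol | O[C@H]1CC(C)(C)[C@H]2CC=C(C)C(=C)[C@@]2(C)C1 | intermediate
22 | (3R)-5-methoxy-3-methyl-5-oxopentanoic acid | OC(=O)C[C@@H](C)CC(=O)OC | starting material
23 | methyl (3S)-4-bromo-3-methylbutanoate | BrC[C@@H](C)CC(=O)OC | intermediate
24 | B-alkyl-9-BBN at C-11 (9β-H), the C-2 hydroxyl carried as its 9-BBN borinate | B3(C4CCCC3CCC4)O[C@H]1CC(C)(C)[C@H]2CC=C(C)[C@@H](CB3C4CCCC3CCC4)[C@@]2(C)C1 | intermediate (not isolated)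
25 | methyl (3R)-5-[(1R,4aR,7S,8aS)-7-hydroxy-2,5,5,8a-tetramethyl-1,4,4a,5,6,7,8,8a-octahydronaphthalen-1-yl]-3-methylpentanoate | O[C@H]1CC(C)(C)[C@H]2CC=C(C)[C@@H](CC[C@@H](C)CC(=O)OC)[C@@]2(C)C1 | intermediate
26 | angelic acid, (2Z)-2-methylbut-2-enoic acid | C/C=C(/C)C(=O)O | starting material
27 | (2Z)-2-methylbut-2-enoic 2,4,6-trichlorobenzoic anhydride | C/C=C(/C)C(=O)OC(=O)c1c(Cl)cc(Cl)cc1Cl | intermediate (not isolated)
28 | methyl (3R)-3-methyl-5-[(1R,4aR,7S,8aS)-2,5,5,8a-tetramethyl-7-{[(2Z)-2-methylbut-2-enoyl]oxy}-1,4,4a,5,6,7,8,8a-octahydronaphthalen-1-yl]pentanoate | C/C=C(/C)C(=O)O[C@H]1CC(C)(C)[C@H]2CC=C(C)[C@@H](CC[C@@H](C)CC(=O)OC)[C@@]2(C)C1 | intermediate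
29 | (3R)-3-methyl-5-[(1R,4aR,7S,8aS)-2,5,5,8a-tetramethyl-7-{[(2Z)-2-methylbut-2-enoyl]oxy}-1,4,4a,5,6,7,8,8a-octahydronaphthalen-1-yl]pentanoic acid | C/C=C(/C)C(=O)O[C@H]1CC(C)(C)[C@H]2CC=C(C)[C@@H](CC[C@@H](C)CC(=O)O)[C@@]2(C)C1 | target

**Step count and risks**

Total step count: 15. Longest linear sequence: 14 steps (steps 1–11 and 13–15; step 12 makes the side-chain bromide).

Steps most likely to fail:

1. Step 7 (key step). What may go wrong: cation 12 may lose a proton from the C-10 methyl group (net carbonyl-ene reaction) instead of undergoing the 1,2-shift, the C-8–C-9 bond may migrate in place of C-5–C-9 to give a bridged ketone, or the tertiary silyl ether may ionise before the aldehyde is engaged. Fallback: the two events are separated. Aldehyde 11 is cyclised under carbonyl-ene conditions (Me2AlCl, CH2Cl2, −78 °C; type 2 ene reaction forming the same C-1–C-2 bond) to the trans-fused 4,4-dimethyl-8-methylidene-8a-(triethylsilyloxy)decahydroazulen-6-ol F1. F1 is then treated with a catalytic strong Brønsted acid (HNTf2, CH2Cl2, −78 °C): protonation of the exocyclic methylene regenerates the C-10 cation without a Lewis acid on oxygen, and the semipinacol shift of C-5 with loss of the silyl group brings the route back at 13.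

2. Step 8. What may go wrong: the triflate may eliminate to the ring-A alkenes faster than the carbonyl oxygen closes the bridge. Fallback: an oxidation–reduction sequence from 13. Dess–Martin oxidation gives (4aR,8aS)-5,5,8a-trimethylhexahydronaphthalene-1,7(2H,8H)-dione F2. Reduction with LiB(s-Bu)3H (THF, −78 °C) should touch only the unhindered C-2 ketone. In the chair that keeps the C-10 methyl equatorial, hydride should come from the β-face because the α-face is closed by the axial C-9 and the axial C-4 methyl; this gives 17. This selectivity rests on that chair being the reacting conformer and is the weak point of the fallback.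

3. Step 13. What may go wrong: oxidative addition of the β-branched bromide may be slow, so that β-hydride elimination and protodeboronation of the borane take over; the hydroboration may also lose facial selectivity. Fallback (for the coupling; C-9 is still set by hydroboration): diene 21 is hydroborated as before but oxidised (9-BBN; NaOH, H2O2) to (2S,4aR,8R,8aS)-8-(hydroxymethyl)-4,4,7,8a-tetramethyl-1,2,3,4,4a,5,8,8a-octahydronaphthalen-2-ol F3. The primary hydroxyl is exchanged selectively for iodide (I2, PPh3, imidazole, 0 °C) to give (2S,4aR,8R,8aS)-8-(iodomethyl)-4,4,7,8a-tetramethyl-1,2,3,4,4a,5,8,8a-octahydronaphthalen-2-ol F4. F4 is joined with [(2S)-4-methoxy-2-methyl-4-oxobutyl]zinc bromide F5, made from 23 and zinc dust, in a Negishi alkyl–alkyl coupling (Pd2(dba)3, tricyclopentylphosphine, N-methylimidazole, THF/NMP, 80 °C) to return at 25.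

Further compounds
F1 | step 7 | 4,4-dimethyl-8-methylidene-8a-(triethylsilyloxy)decahydroazulen-6-ol (trans-fused ene product) | C=C1C[C@H](O)CC(C)(C)[C@H]2CCC[C@]12O[Si](CC)(CC)CC
F2 | step 8 | (4aR,8aS)-5,5,8a-trimethylhexahydronaphthalene-1,7(2H,8H)-dione | O=C1CC(C)(C)[C@H]2CCCC(=O)[C@@]2(C)C1
F3 | step 13 | (2S,4aR,8R,8aS)-8-(hydroxymethyl)-4,4,7,8a-tetramethyl-1,2,3,4,4a,5,8,8a-octahydronaphthalen-2-ol | O[C@H]1CC(C)(C)[C@H]2CC=C(C)[C@@H](CO)[C@@]2(C)C1
F4 | step 13 | (2S,4aR,8R,8aS)-8-(iodomethyl)-4,4,7,8a-tetramethyl-1,2,3,4,4a,5,8,8a-octahydronaphthalen-2-ol | O[C@H]1CC(C)(C)[C@H]2CC=C(C)[C@@H](CI)[C@@]2(C)C1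
F5 | step 13 | [(2S)-4-methoxy-2-methyl-4-oxobutyl]zinc bromide | Br[Zn]C[C@@H](C)CC(=O)OC
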